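**Plan**

- Cuts (labdane numbering): the acetate; the C9–C11 bond together with the C8=C17/C9–H array, back to a ring B ketone at C9 that carries the future C17 as an alkoxymethylene group on C8; then ring A at C1–C10 and C3–C4 in one [3+3] operation; last C4–C5.
- Enabling feature: in ring A an unsubstituted C1–C2–C3 trimethylene spans two quaternary carbons, C4 and C10, that are 1,3-related through C5 and each lie α to a carbonyl-level carbon (C18 ester; C9 as ketone), so both can act as enolate carbons towards one 1,3-dielectrophile.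
- Forward: ring B is bought (2-methylcyclohexenone); C4–C5 by asymmetric Mukaiyama–Michael addition; C8 blocked; ring A by one-flask double alkylation with 1-chloro-3-iodopropane; side chain by organolithium addition and transposition; C8=C17 with C9–H by diazene retro-ene; deprotection; acetylation.
- Stereochemistry: C5 from the chiral catalyst; C10 by alkylation anti to the C5 substituent; C4 by A(1,3)-controlled chair closure; C9 by intramolecular hydrogen delivery to the α-face; 13E from the bought enynol.
- Helpers: isopropoxymethylene group (blocks C8, then becomes C17), tert-butyl ester, TBS ether.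

Key step: step 5

Remark: labdane numbering is used for all positions; the target is 15-acetoxylabda-8(17),13E-dien-18-oic acid, (4R,5R,9S,10R), with 4α-carboxyl and 4β-methyl.
Remark: 13 is taken as purchasable in pure E form; the (S)-configured catalyst of step 2 is assumed to give the (R) centre at C5, otherwise its mirror image is used.

**Step 1**
Reactants: 1 tert-butyl propanoate
Product: 2 1-tert-butoxy-1-(trimethylsilyloxy)prop-1-ene (E/Z mixture)
Conditions: LiN(iPr)2 (LDA), THF, −78 °C; Me3SiCl, −78 → 23 °C
Reagents that add atoms: chlorotrimethylsilane, C[Si](C)(C)Cl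
Why: O-silylation of the lithium enolate of a tert-butyl ester (silyl ketene acetal formation) is standard and creates no lasting stereocentre.

**Step 2**
Reactants: 2 1-tert-butoxy-1-(trimethylsilyloxy)prop-1-ene; 3 2-methylcyclohex-2-en-1-one
Product: 5 tert-butyl 2-[(1R)-2-methyl-3-oxocyclohexyl]propanoate, via silyl enol ether 4 (not isolated)
Conditions: (S)-B-(o-tolyl)-diphenylprolinol oxazaborolidine·HNTf2 (20 mol %), Ph3PO (25 mol %), toluene, −20 °C; then 1 M HCl, THF, 0 °C
Reagents that add atoms: none
Why: a chiral oxazaborolidinium-catalysed Mukaiyama–Michael addition should deliver the ketene acetal to one face of the enone, the catalyst setting C5 as (R), while the C4 and C10 methine centres form as mixtures that are erased later through enolates.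

**Step 3**
Reactants: 5 tert-butyl 2-[(1R)-2-methyl-3-oxocyclohexyl]propanoate
Product: 6 tert-butyl 2-[(1R)-4-(hydroxymethylidene)-2-methyl-3-oxocyclohexyl]propanoate
Conditions: NaH, HCO2Et, cat. EtOH, THF, 0 → 23 °C; aq. HCl work-up
Reagents that add atoms: ethyl formate, CCOC=O
Why: the crossed Claisen condensation with ethyl formate should occur at the only methylene α to the ketone (C8), driven by the stable enolate of the β-keto aldehyde, and adds the future C17 without a new stereocentre.

**Step 4**
Reactants: 6 tert-butyl 2-[(1R)-4-(hydroxymethylidene)-2-methyl-3-oxocyclohexyl]propanoate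
Product: 7 tert-butyl 2-[(1R)-2-methyl-3-oxo-4-[(E)-(propan-2-yloxy)methylidene]cyclohexyl]propanoate
Conditions: 2-iodopropane, K2CO3, acetone, reflux
Reagents that add atoms: 2-iodopropane, CC(C)I
Why: O-alkylation of the hydroxymethylene ketone with a secondary iodide gives the alkoxymethylene (vinylogous ester) blocking group, which removes the acidic C8 position so that C10–H becomes the most acidic C–H.

**Step 5**
Reactants: 7 tert-butyl 2-[(1R)-2-methyl-3-oxo-4-[(E)-(propan-2-yloxy)methylidene]cyclohexyl]propanoate; 8 1-chloro-3-iodopropane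
Product: 12 tert-butyl (1R,4aS,8aR)-1,4a-dimethyl-5-oxo-6-[(E)-(propan-2-yloxy)methylidene]decahydronaphthalene-1-carboxylate, via C10 lithium enolate 9 (not isolated), via chloropropyl ketone 10 (not isolated), via ester lithium enolate 11 (not isolated)
Conditions: LiN(iPr)2 (1.0 equiv), THF, −78 → −30 °C; 8 (1.2 equiv), DMPU, −78 → 0 °C; then LiN(iPr)2 (1.3 equiv), −78 → 40 °C
Reagents that add atoms: none
Why: One equivalent of LDA forms only the cross-conjugated C10 lithium enolate 9 (C8 is blocked and the ketone α′-proton is several pKa units more acidic than the ester α-proton), which is C-alkylated by the iodide end of 8 to give 10; the second charge of LDA then forms the ester enolate 11, which displaces chloride intramolecularly and closes ring A. The closest known reaction types are the α′-alkylation of alkoxymethylene-blocked ketones to quaternary centres and the intramolecular alkylation of ester enolates, merged here into a [3+3] annulation with a 1,3-dielectrophile. Ring A closes in the 6-(enolexo)-exo-tet mode. C10 is set in the intermolecular step: the C5 substituent lies pseudoaxial to avoid A(1,2) strain with the C10 methyl and the electrophile enters anti to it, which puts C1 trans to C4 and so gives the trans ring fusion. C4 is set in the ring closure: A(1,3) strain holds C5–H in the plane of the tetrasubstituted ester enolate, and the chair transition state then leaves the ester group equatorial (α) and the methyl axial (β). The step needs site selectivity (C10 before C4, secured by the acidity order and the order of base addition), iodide-over-chloride selectivity in the first alkylation and C- over O-alkylation (lithium enolates, primary iodide).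

**Step 6**
Reactants: 13 (2E)-3-methylpent-2-en-4-yn-1-ol
Product: 14 tert-butyldimethyl{[(2E)-3-methylpent-2-en-4-yn-1-yl]oxy}silane
Conditions: TBSCl, imidazole, CH2Cl2, 0 → 23 °C
Reagents that add atoms: tert-butyldimethylsilyl chloride, CC(C)(C)[Si](C)(C)Cl
Why: silylation of a primary allylic alcohol is routine and protects O15 against the organometallic steps; the E-alkene is untouched.

**Step 7**
Reactants: 14 tert-butyldimethyl{[(2E)-3-methylpent-2-en-4-yn-1-yl]oxy}silane
Product: 15 tert-butyldimethyl{[(2E)-3-methylpenta-2,4-dien-1-yl]oxy}silane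
Conditions: H2 (1 atm), Pd/CaCO3 poisoned with Pb(OAc)2, quinoline, hexane, 23 °C
Reagents that add atoms: none
Why: semihydrogenation of the terminal alkyne over poisoned palladium should stop at the vinyl group and leave the trisubstituted E-alkene unchanged.

**Step 8**
Reactants: 15 tert-butyldimethyl{[(2E)-3-methylpenta-2,4-dien-1-yl]oxy}silane
Product: 17 tert-butyl{[(2E)-5-iodo-3-methylpent-2-en-1-yl]oxy}dimethylsilane, via alkylzirconocene chloride 16 (not isolated)
Conditions: Cp2Zr(H)Cl, THF, 23 °C; then I2, 0 °C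
Reagents that add atoms: iodine, II
Why: hydrozirconation adds Zr–H across the less hindered terminal vinyl group with zirconium on the end carbon, and iodinolysis of the C–Zr bond gives the primary iodide with the 13E alkene intact.

**Step 9**
Reactants: 17 tert-butyl{[(2E)-5-iodo-3-methylpent-2-en-1-yl]oxy}dimethylsilane; 12 tert-butyl (1R,4aS,8aR)-1,4a-dimethyl-5-oxo-6-[(E)-(propan-2-yloxy)methylidene]decahydronaphthalene-1-carboxylate
Product: 20 tert-butyl 15-[(tert-butyldimethylsilyl)oxy]-17-oxolabda-8,13E-dien-18-oate, via organolithium 18 (not isolated), via lithium alkoxide 19 (not isolated)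
Conditions: 17, t-BuLi (2.1 equiv), Et2O, −78 °C; then 12, THF, −78 → 0 °C; then 0.5 M HCl, THF, 0 °C
Reagents that add atoms: water, O
Why: iodine–lithium exchange followed by 1,2-addition to the non-enolisable vinylogous ester carbonyl and acid-promoted allylic transposition with enol ether hydrolysis (Stork–Danheiser-type) should place the side chain on C9 and turn the blocking carbon into the C17 aldehyde; the carbinol centre is destroyed.

**Step 10**
Reactants: 20 tert-butyl 15-[(tert-butyldimethylsilyl)oxy]-17-oxolabda-8,13E-dien-18-oate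
Product: 23 tert-butyl 15-[(tert-butyldimethylsilyl)oxy]labda-8(17),13E-dien-18-oate, via tosylhydrazone 21 (not isolated), via allylic diazene 22 (not isolated)
Conditions: TsNHNH2, THF, 23 °C; catecholborane, CHCl3, 0 °C; then NaOAc·3H2O, 60 °C
Reagents that add atoms: none
Why: reduction of the unsaturated tosylhydrazone and loss of sulfinate give an allylic diazene whose retro-ene loss of N2 moves the alkene to C8=C17 and delivers hydrogen to C9 from the α-face, away from the axial C10 methyl, which sets 9S with the side chain equatorial.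

**Step 11**
Reactants: 23 tert-butyl 15-[(tert-butyldimethylsilyl)oxy]labda-8(17),13E-dien-18-oate
Product: 25 15-hydroxylabda-8(17),13E-dien-18-oic acid, via trimethylsilyl ester 24 (not isolated)
Conditions: Me3SiOTf, 2,6-lutidine, CH2Cl2, 0 °C; then Bu4NF, THF, 23 °C; aq. NH4Cl work-up
Reagents that add atoms: none
Why: buffered silyl triflate converts the tert-butyl ester into the silyl ester without free acid that could move the exocyclic alkene, and fluoride then removes both silyl groups; no stereocentre is touched.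

**Step 12**
Reactants: 25 15-hydroxylabda-8(17),13E-dien-18-oic acid
Product: 26 15-acetoxylabda-8(17),13E-dien-18-oic acid (target)
Conditions: Ac2O (1.2 equiv), pyridine, CH2Cl2, 0 °C; aq. NaHCO3 then citric acid work-up
Reagents that add atoms: acetic anhydride, CC(=O)OC(C)=O
Why: the primary allylic alcohol should be acylated far faster than the hindered tertiary carboxyl group, which is returned as the free acid on aqueous work-up.

**Compound list**

1 | tert-butyl propanoate | CCC(=O)OC(C)(C)C | starting material
2 | 1-tert-butoxy-1-(trimethylsilyloxy)prop-1-ene (E/Z mixture) | CC=C(OC(C)(C)C)O[Si](C)(C)C | intermediate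
3 | 2-methylcyclohex-2-en-1-one | CC1=CCCCC1=O | starting material
4 | tert-butyl 2-[(1S)-2-methyl-3-(trimethylsilyloxy)cyclohex-2-en-1-yl]propanoate (epimers at the propanoate α-carbon) | C[Si](C)(C)OC=1CCC[C@@H](C(C)C(=O)OC(C)(C)C)C=1C | intermediate
5 | tert-butyl 2-[(1R)-2-methyl-3-oxocyclohexyl]propanoate (epimers at ring C2 and the propanoate α-carbon) | O=C1CCC[C@@H](C(C)C(=O)OC(C)(C)C)C1C | intermediate
6 | tert-butyl 2-[(1R)-4-(hydroxymethylidene)-2-methyl-3-oxocyclohexyl]propanoate | O=C1C(=CO)CC[C@@H](C(C)C(=O)OC(C)(C)C)C1C | intermediate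
7 | tert-butyl 2-[(1R)-2-methyl-3-oxo-4-[(E)-(propan-2-yloxy)methylidene]cyclohexyl]propanoate | CC(C)O/C=C1\CC[C@@H](C(C)C(=O)OC(C)(C)C)C(C)C1=O | intermediate
8 | 1-chloro-3-iodopropane | ClCCCI | starting material
9 | C10 lithium enolate of 7 (C5 as in 7) | CC(C)O/C=C1\CC[C@@H](C(C)C(=O)OC(C)(C)C)C(C)=C1O[Li] | intermediate
10 | tert-butyl 2-[(1S,2S)-2-(3-chloropropyl)-2-methyl-3-oxo-4-[(E)-(propan-2-yloxy)methylidene]cyclohexyl]propanoate | CC(C)O/C=C1\CC[C@@H](C(C)C(=O)OC(C)(C)C)[C@](C)(CCCCl)C1=O | intermediate
11 | ester lithium enolate of 10 (C5 and C10 as in 10) | CC(C)O/C=C1\CC[C@@H](C(C)=C(O[Li])OC(C)(C)C)[C@](C)(CCCCl)C1=O | intermediate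
12 | tert-butyl (1R,4aS,8aR)-1,4a-dimethyl-5-oxo-6-[(E)-(propan-2-yloxy)methylidene]decahydronaphthalene-1-carboxylate | CC(C)O/C=C1\CC[C@@H]2[C@](C)(CCC[C@@]2(C)C(=O)OC(C)(C)C)C1=O | intermediate
13 | (2E)-3-methylpent-2-en-4-yn-1-ol | C#C/C(C)=C/CO | starting material
14 | tert-butyldimethyl{[(2E)-3-methylpent-2-en-4-yn-1-yl]oxy}silane | C#C/C(C)=C/CO[Si](C)(C)C(C)(C)C | intermediate
15 | tert-butyldimethyl{[(2E)-3-methylpenta-2,4-dien-1-yl]oxy}silane | C=C/C(C)=C/CO[Si](C)(C)C(C)(C)C | intermediate
16 | chloro{(3E)-5-[(tert-butyldimethylsilyl)oxy]-3-methylpent-3-en-1-yl}zirconocene (cyclopentadienyl rings drawn σ-bonded) | Cl[Zr](CC/C(C)=C/CO[Si](C)(C)C(C)(C)C)(C1C=CC=C1)C1C=CC=C1 | intermediate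
17 | tert-butyl{[(2E)-5-iodo-3-methylpent-2-en-1-yl]oxy}dimethylsilane | ICC/C(C)=C/CO[Si](C)(C)C(C)(C)C | intermediate
18 | {(3E)-5-[(tert-butyldimethylsilyl)oxy]-3-methylpent-3-en-1-yl}lithium | [Li]CC/C(C)=C/CO[Si](C)(C)C(C)(C)C | intermediate
19 | lithium alkoxide from 1,2-addition of 18 to the C9 carbonyl of 12 (C9 carbinol configuration undefined; other centres as in 12) | CC(C)O/C=C1\CC[C@@H]2[C@](C)(CCC[C@@]2(C)C(=O)OC(C)(C)C)C1(O[Li])CC/C(C)=C/CO[Si](C)(C)C(C)(C)C | intermediate
20 | tert-butyl 15-[(tert-butyldimethylsilyl)oxy]-17-oxolabda-8,13E-dien-18-oate (5α-H, 10β-methyl, 4α-ester) | O=CC=1CC[C@@H]2[C@](C)(CCC[C@@]2(C)C(=O)OC(C)(C)C)C=1CC/C(C)=C/CO[Si](C)(C)C(C)(C)C | intermediate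
21 | 4-methylbenzenesulfonylhydrazone of 20 at C17 | Cc1ccc(cc1)S(=O)(=O)NN=CC=1CC[C@@H]2[C@](C)(CCC[C@@]2(C)C(=O)OC(C)(C)C)C=1CC/C(C)=C/CO[Si](C)(C)C(C)(C)C | intermediate
22 | C17 monoalkyl diazene of the labda-8,13E-diene (ring centres as in 20) | N=NCC=1CC[C@@H]2[C@](C)(CCC[C@@]2(C)C(=O)OC(C)(C)C)C=1CC/C(C)=C/CO[Si](C)(C)C(C)(C)C | intermediate
23 | tert-butyl 15-[(tert-butyldimethylsilyl)oxy]labda-8(17),13E-dien-18-oate (4R,5R,9S,10R) | C=C1CC[C@@H]2[C@](C)(CCC[C@@]2(C)C(=O)OC(C)(C)C)[C@H]1CC/C(C)=C/CO[Si](C)(C)C(C)(C)C | intermediate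
24 | trimethylsilyl 15-[(tert-butyldimethylsilyl)oxy]labda-8(17),13E-dien-18-oate | C=C1CC[C@@H]2[C@](C)(CCC[C@@]2(C)C(=O)O[Si](C)(C)C)[C@H]1CC/C(C)=C/CO[Si](C)(C)C(C)(C)C | intermediate
25 | 15-hydroxylabda-8(17),13E-dien-18-oic acid (4R,5R,9S,10R) | C=C1CC[C@@H]2[C@](C)(CCC[C@@]2(C)C(=O)O)[C@H]1CC/C(C)=C/CO | intermediate
26 | 15-acetoxylabda-8(17),13E-dien-18-oic acid; (1R,4aR,5S,8aR)-5-[(3E)-5-(acetyloxy)-3-methylpent-3-en-1-yl]-1,4a-dimethyl-6-methylidenedecahydronaphthalene-1-carboxylic acid | C=C1CC[C@@H]2[C@](C)(CCC[C@@]2(C)C(=O)O)[C@H]1CC/C(C)=C/COC(C)=O | target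

**Summary**

Total step count: 12. Longest linear sequence: 9 steps (steps 1–5 and 9–12).

Steps most likely to fail:

Step 5. The hindered tetrasubstituted C10 enolate may be alkylated only slowly by the unactivated primary iodide, so that proton transfer, O-alkylation and elimination of the dihalide compete, and the chloride may close the ring too slowly. The fallback sets out from 7 and builds the tether stepwise with an activated electrophile. The C10 enolate (LDA) is allylated with allyl bromide to tert-butyl 2-[(1S,2S)-2-methyl-3-oxo-2-(prop-2-en-1-yl)-4-[(E)-(propan-2-yloxy)methylidene]cyclohexyl]propanoate F1. Hydroboration–oxidation of the terminal alkene (9-BBN; NaBO3·4H2O) gives the 3-hydroxypropyl ketone F2, and Appel iodination (I2, PPh3, imidazole) gives the 3-iodopropyl ketone F3. Treatment with LDA and DMPU then closes ring A through the ester enolate and comes back to the route at 12.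

Step 9. The organolithium may act as a base at C7, or fail to add to the poorly electrophilic vinylogous ester carbonyl next to the quaternary C10. The fallback sets out from 12 and joins the side chain by cross-coupling instead. Alkaline removal of the blocking group (KOH, aq. EtOH, reflux) gives tert-butyl (1R,4aS,8aR)-1,4a-dimethyl-5-oxodecahydronaphthalene-1-carboxylate F4. Vilsmeier–Haack bromoformylation (PBr3, DMF, CHCl3) gives tert-butyl (1R,4aS,8aS)-5-bromo-6-formyl-1,4a-dimethyl-1,2,3,4,4a,7,8,8a-octahydronaphthalene-1-carboxylate F5. B-alkyl Suzuki–Miyaura coupling of F5 with 9-[(3E)-5-[(tert-butyldimethylsilyl)oxy]-3-methylpent-3-en-1-yl]-9-borabicyclo[3.3.1]nonane F6 (from 15 and 9-BBN; Pd(dppf)Cl2, AsPh3, Cs2CO3, DMF/THF/H2O) comes back to the route at 20.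

Step 2. The catalyst may discriminate the faces of the α-methylated enone poorly, giving low enantiomeric purity at C5. The fallback sets out from 2 and uses the parent enone, the substrate class on which this catalysis is established. The same catalysed Mukaiyama–Michael addition to cyclohex-2-en-1-one, worked up without acid, gives tert-butyl 2-[(1R)-3-(trimethylsilyloxy)cyclohex-2-en-1-yl]propanoate F7. Cleavage of the silyl enol ether with MeLi to the regiodefined lithium enolate and methylation with MeI then installs the C10 methyl and comes back to the route at 5.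

**Further compounds**

F1 | step 5 | tert-butyl 2-[(1S,2S)-2-methyl-3-oxo-2-(prop-2-en-1-yl)-4-[(E)-(propan-2-yloxy)methylidene]cyclohexyl]propanoate | CC(C)O/C=C1\CC[C@@H](C(C)C(=O)OC(C)(C)C)[C@](C)(CC=C)C1=O
F2 | step 5 | tert-butyl 2-[(1S,2S)-2-(3-hydroxypropyl)-2-methyl-3-oxo-4-[(E)-(propan-2-yloxy)methylidene]cyclohexyl]propanoate | CC(C)O/C=C1\CC[C@@H](C(C)C(=O)OC(C)(C)C)[C@](C)(CCCO)C1=O
F3 | step 5 | tert-butyl 2-[(1S,2S)-2-(3-iodopropyl)-2-methyl-3-oxo-4-[(E)-(propan-2-yloxy)methylidene]cyclohexyl]propanoate | CC(C)O/C=C1\CC[C@@H](C(C)C(=O)OC(C)(C)C)[C@](C)(CCCI)C1=O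
F4 | step 9 | tert-butyl (1R,4aS,8aR)-1,4a-dimethyl-5-oxodecahydronaphthalene-1-carboxylate | C1CC[C@@H]2[C@](C)(CCC[C@@]2(C)C(=O)OC(C)(C)C)C1=O
F5 | step 9 | tert-butyl (1R,4aS,8aS)-5-bromo-6-formyl-1,4a-dimethyl-1,2,3,4,4a,7,8,8a-octahydronaphthalene-1-carboxylate | O=CC=1CC[C@@H]2[C@](C)(CCC[C@@]2(C)C(=O)OC(C)(C)C)C=1Br
F6 | step 9 | 9-[(3E)-5-[(tert-butyldimethylsilyl)oxy]-3-methylpent-3-en-1-yl]-9-borabicyclo[3.3.1]nonane | B1(CC/C(C)=C/CO[Si](C)(C)C(C)(C)C)C2CCCC1CCC2
F7 | step 2 | tert-butyl 2-[(1R)-3-(trimethylsilyloxy)cyclohex-2-en-1-yl]propanoate | C[Si](C)(C)OC=1CCC[C@@H](C(C)C(=O)OC(C)(C)C)C=1
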